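**Plan**

- Retrosynthesis, in order: the five O–benzyl bonds (global protection), the ester C–O bond from the benzoate to the (S)-3-oxybutanoic acid arm, the ring–carboxyl C–C bond, the ester C–O bond between the two aliphatic acyl units, the two bonds at the carbonyl carbon of the inner acyl unit (ester C–O and C(=O)–CH2), and last the aryl–CH2 bond.
- Enabling feature: the inner acyl unit is a 3-oxygenated butanoyl group, O–C(=O)–CH2–CH(O)–CH3. Its C2, C3, C4 and the C3 oxygen are the atoms of a methyloxirane ring and its carbonyl carbon is one CO. The terminal 3,4-dihydroxybutanoyl unit has the same C(=O)–CH2–CH(O) pattern (glycidyl ether plus CO).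
- Forward: the chain grows linearly outward from the arene and no ring is formed. The order is aryl–CH2 bond by Grignard opening of (R)-propylene oxide, inner unit by Co2(CO)8-catalysed carbonylation of a second (R)-propylene oxide with the aryl carbinol as acyl acceptor, terminal unit by esterification, ring formylation and oxidation, Mitsunobu esterification, hydrogenolysis.
- Stereochemistry: all four centres are purchased. Two come from (R)-propylene oxide and one from (R)-benzyl glycidyl ether, each retained because only the oxirane CH2 is attacked. The (S) centre comes from (R)-3-hydroxybutanoic acid by Mitsunobu inversion.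
- Control of single homologation: in the key step the epoxide is the limiting component and the carbinol is present in threefold excess, the surplus being recovered unchanged. The terminal unit is carbonylated separately in methanol, where the large excess of alcohol rules out chain growth, and is then attached as its O-benzylated acid.

Key step: step 2

Step 1
Reactants: 1 1,3-bis(benzyloxy)-5-bromobenzene; 2 (R)-propylene oxide [(2R)-2-methyloxirane]
Product: 4 (2R)-1-[3,5-bis(benzyloxy)phenyl]propan-2-ol, via arylmagnesium bromide 3 (not isolated)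
Conditions: Mg, THF, reflux; then CuI (10 mol %), 2, −30 °C to 0 °C; aq. NH4Cl
Reagents that add atoms: none
Why: CuI-catalysed Grignard opening of a terminal epoxide, well established for aryl Grignard reagents: the arylcopper species formed from 3 and CuI attacks the unsubstituted CH2 of 2 by SN2, which forms the aryl–CH2 bond without touching the C–O bond at the stereocentre, so the (R) configuration of the oxirane is carried into the carbinol of 4.

Step 2
Reactants: 4 (2R)-1-[3,5-bis(benzyloxy)phenyl]propan-2-ol; 2 (R)-propylene oxide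
Product: 5 (2R)-1-[3,5-bis(benzyloxy)phenyl]propan-2-yl (3R)-3-hydroxybutanoate
Conditions: Co2(CO)8 (5 mol %), 3-hydroxypyridine (10 mol %), CO (40 bar), THF (about 2 M in 4), 60 °C; 2 limiting, 4 in threefold excess
Reagents that add atoms: carbon monoxide, [C-]#[O+]
Why: Proposed new method: Co2(CO)8 and 3-hydroxypyridine should generate [Co(CO)4]− paired with a protic pyridinium/pyridinol partner that activates the oxirane oxygen while [Co(CO)4]− opens the ring by SN2 attack at the unsubstituted CH2; CO then inserts into the new C–Co bond to forge the CH2–C(=O) bond, and the resulting (R)-3-hydroxybutanoyl–Co(CO)4 species is cleaved by the secondary hydroxyl of 4, with the pyridinol shuttling the proton, which forms the ester C–O bond and returns HCo(CO)4 to the cycle, so that the step is a three-component addition of 4, 2 and CO in which nothing is split off. The closest known reaction type is the alkoxycarbonylation of enantiopure terminal epoxides to 3-hydroxy esters by Co2(CO)8 and 3-hydroxypyridine in excess methanol, supported by the alternating copolymerisation of propylene oxide with CO by the same catalyst pair, where chain growth is thought to proceed by acyl transfer to a secondary hydroxyl chain end; what is new is a secondary alcohol used as a reaction partner in a few-fold amount and not as co-solvent. No ring is closed and no stereocentre is created: the carbinol centre of 4 is untouched and the oxirane centre is retained because only its CH2 carbon is attacked, so both (R) centres of 5 are inherited. The step needs regioselective opening at CH2, secured by the steric bias of the methyl-substituted oxirane toward the bulky, soft [Co(CO)4]− nucleophile. It also needs single homologation, secured by keeping the epoxide limiting against a threefold excess of 4 at high concentration and by the lower nucleophilicity of the product hydroxyl, which is inductively deactivated and hydrogen-bonded to its own ester carbonyl.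

Step 3
Reactants: 6 (R)-benzyl glycidyl ether [(2R)-2-[(benzyloxy)methyl]oxirane]
Product: 7 methyl (3R)-4-(benzyloxy)-3-hydroxybutanoate
Conditions: Co2(CO)8 (5 mol %), 3-hydroxypyridine (10 mol %), CO (40 bar), MeOH–THF, 60 °C
Reagents that add atoms: carbon monoxide, [C-]#[O+]; methanol, CO
Why: Methoxycarbonylation of an enantiopure terminal epoxide with Co2(CO)8 and 3-hydroxypyridine is a known reaction type: [Co(CO)4]− opens 6 at its ring CH2, CO inserts and methanol in large excess cleaves the acyl–Co(CO)4 species, so the oxirane centre is retained as the (R) carbinol and a second insertion at the new hydroxyl cannot compete.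

Step 4
Reactants: 7 methyl (3R)-4-(benzyloxy)-3-hydroxybutanoate
Product: 8 methyl (3R)-3,4-bis(benzyloxy)butanoate
Conditions: BnOC(=NH)CCl3, TfOH (cat.), CH2Cl2–cyclohexane, 0 °C to rt
Reagents that add atoms: benzyl 2,2,2-trichloroacetimidate, N=C(OCc1ccccc1)C(Cl)(Cl)Cl
Why: Acid-catalysed O-benzylation with a trichloroacetimidate is the standard base-free way to benzylate a β-hydroxy ester, which avoids the elimination and retro-aldol pathways of alkoxide conditions and leaves the stereocentre untouched.

Step 5
Reactants: 8 methyl (3R)-3,4-bis(benzyloxy)butanoate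
Product: 9 (3R)-3,4-bis(benzyloxy)butanoic acid
Conditions: LiOH, THF–H2O, 0 °C; then 1 M HCl to pH 3
Reagents that add atoms: lithium hydroxide, [Li+].[OH-]
Why: Saponification of a methyl ester with LiOH at low temperature should be much faster than E1cB loss of the β-benzyloxy group, and acidification then frees the acid with the β-stereocentre unchanged.

Step 6
Reactants: 5 (2R)-1-[3,5-bis(benzyloxy)phenyl]propan-2-yl (3R)-3-hydroxybutanoate; 9 (3R)-3,4-bis(benzyloxy)butanoic acid
Product: 10 (2R)-4-{[(2R)-1-[3,5-bis(benzyloxy)phenyl]propan-2-yl]oxy}-4-oxobutan-2-yl (3R)-3,4-bis(benzyloxy)butanoate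
Conditions: EDC·HCl, DMAP (cat.), CH2Cl2, 0 °C to rt
Reagents that add atoms: none
Why: Steglich-type carbodiimide esterification with DMAP as acyl-transfer catalyst joins acid 9 to the only free hydroxyl of 5, and since no bond to a stereocentre is broken all three centres are retained.

Step 7
Reactants: 10 (2R)-4-{[(2R)-1-[3,5-bis(benzyloxy)phenyl]propan-2-yl]oxy}-4-oxobutan-2-yl (3R)-3,4-bis(benzyloxy)butanoate
Product: 12 (2R)-4-{[(2R)-1-[3,5-bis(benzyloxy)-2-formylphenyl]propan-2-yl]oxy}-4-oxobutan-2-yl (3R)-3,4-bis(benzyloxy)butanoate, via aryl iminium chloride 11 (not isolated)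
Conditions: POCl3, DMF, 0 °C to rt; then aq. NaOAc
Reagents that add atoms: N,N-dimethylformamide, CN(C)C=O; water, O
Why: Vilsmeier–Haack formylation of a ring activated by two benzyloxy groups should occur at the carbon ortho to the side chain and para to one ether in preference to the more crowded carbon between the two ethers, as is usual for 3,5-dialkoxy-alkylbenzenes, and buffered aqueous work-up hydrolyses iminium salt 11 to the aldehyde while esters and benzyl ethers survive.

Step 8
Reactants: 12 (2R)-4-{[(2R)-1-[3,5-bis(benzyloxy)-2-formylphenyl]propan-2-yl]oxy}-4-oxobutan-2-yl (3R)-3,4-bis(benzyloxy)butanoate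
Product: 13 2,4-bis(benzyloxy)-6-[(2R)-2-{[(3R)-3-{[(3R)-3,4-bis(benzyloxy)butanoyl]oxy}butanoyl]oxy}propyl]benzoic acid
Conditions: NaClO2, NaH2PO4, 2-methyl-2-butene, t-BuOH–THF–H2O, 0 °C to rt
Reagents that add atoms: sodium chlorite, [Na+].[O-]Cl=O
Why: Pinnick oxidation converts the electron-rich aryl aldehyde to the carboxylic acid under buffered conditions that leave esters and benzyl ethers alone, with 2-methyl-2-butene scavenging HOCl so that the activated ring is not chlorinated.

Step 9
Reactants: 14 (R)-3-hydroxybutanoic acid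
Product: 15 benzyl (3R)-3-hydroxybutanoate
Conditions: BnBr, KHCO3, DMF, rt
Reagents that add atoms: benzyl bromide, BrCc1ccccc1
Why: Carboxylate O-alkylation by SN2 at the benzylic carbon of benzyl bromide under mild bicarbonate conditions esterifies the acid without touching the secondary hydroxyl or the stereocentre.

Step 10
Reactants: 13 2,4-bis(benzyloxy)-6-[(2R)-2-{[(3R)-3-{[(3R)-3,4-bis(benzyloxy)butanoyl]oxy}butanoyl]oxy}propyl]benzoic acid; 15 benzyl (3R)-3-hydroxybutanoate
Product: 16 (2S)-4-(benzyloxy)-4-oxobutan-2-yl 2,4-bis(benzyloxy)-6-[(2R)-2-{[(3R)-3-{[(3R)-3,4-bis(benzyloxy)butanoyl]oxy}butanoyl]oxy}propyl]benzoate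
Conditions: PPh3, DIAD, toluene, 0 °C to rt
Reagents that add atoms: none
Why: In this Mitsunobu esterification the hindered benzoic acid 13 acts as the nucleophile and displaces the oxyphosphonium derived from the (R) alcohol 15 by SN2 with inversion, which sets the (S) centre of the aryl ester and sidesteps acyl activation of a di-ortho-substituted benzoic acid.

Step 11
Reactants: 16 (2S)-4-(benzyloxy)-4-oxobutan-2-yl 2,4-bis(benzyloxy)-6-[(2R)-2-{[(3R)-3-{[(3R)-3,4-bis(benzyloxy)butanoyl]oxy}butanoyl]oxy}propyl]benzoate
Product: 17 (3S)-3-({2-[(2R)-2-{[(3R)-3-{[(3R)-3,4-dihydroxybutanoyl]oxy}butanoyl]oxy}propyl]-4,6-dihydroxybenzoyl}oxy)butanoic acid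
Conditions: H2 (1 atm), Pd(OH)2/C, EtOAc–THF, rt
Reagents that add atoms: none
Why: Catalytic hydrogenolysis should cleave the two aryl benzyl ethers, the two alkyl benzyl ethers and the benzyl ester in one neutral operation, which leaves the three ester links and the four stereocentres, none of them benzylic, untouched.

**Compound list**

1 | 1,3-bis(benzyloxy)-5-bromobenzene | Brc1cc(OCc2ccccc2)cc(OCc2ccccc2)c1 | starting material
2 | (R)-propylene oxide [(2R)-2-methyloxirane] | C[C@@H]1CO1 | starting material
3 | [3,5-bis(benzyloxy)phenyl]magnesium bromide | Br[Mg]c1cc(OCc2ccccc2)cc(OCc2ccccc2)c1 | intermediate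
4 | (2R)-1-[3,5-bis(benzyloxy)phenyl]propan-2-ol | C[C@@H](O)Cc1cc(OCc2ccccc2)cc(OCc2ccccc2)c1 | intermediate
5 | (2R)-1-[3,5-bis(benzyloxy)phenyl]propan-2-yl (3R)-3-hydroxybutanoate | C[C@@H](O)CC(=O)O[C@H](C)Cc1cc(OCc2ccccc2)cc(OCc2ccccc2)c1 | intermediate
6 | (R)-benzyl glycidyl ether [(2R)-2-[(benzyloxy)methyl]oxirane] | C1[C@@H](O1)COCc1ccccc1 | starting material
7 | methyl (3R)-4-(benzyloxy)-3-hydroxybutanoate | COC(=O)C[C@@H](O)COCc1ccccc1 | intermediate
8 | methyl (3R)-3,4-bis(benzyloxy)butanoate | COC(=O)C[C@@H](OCc1ccccc1)COCc1ccccc1 | intermediate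
9 | (3R)-3,4-bis(benzyloxy)butanoic acid | OC(=O)C[C@@H](OCc1ccccc1)COCc1ccccc1 | intermediate
10 | (2R)-4-{[(2R)-1-[3,5-bis(benzyloxy)phenyl]propan-2-yl]oxy}-4-oxobutan-2-yl (3R)-3,4-bis(benzyloxy)butanoate | C[C@H](CC(=O)O[C@H](C)Cc1cc(OCc2ccccc2)cc(OCc2ccccc2)c1)OC(=O)C[C@@H](OCc1ccccc1)COCc1ccccc1 | intermediate
11 | N,N-dimethyl aryl iminium chloride of 12 (ArCH=NMe2+ Cl−) | C[C@H](CC(=O)O[C@H](C)Cc1cc(OCc2ccccc2)cc(OCc2ccccc2)c1C=[N+](C)C)OC(=O)C[C@@H](OCc1ccccc1)COCc1ccccc1.[Cl-] | intermediate
12 | (2R)-4-{[(2R)-1-[3,5-bis(benzyloxy)-2-formylphenyl]propan-2-yl]oxy}-4-oxobutan-2-yl (3R)-3,4-bis(benzyloxy)butanoate | C[C@H](CC(=O)O[C@H](C)Cc1cc(OCc2ccccc2)cc(OCc2ccccc2)c1C=O)OC(=O)C[C@@H](OCc1ccccc1)COCc1ccccc1 | intermediate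
13 | 2,4-bis(benzyloxy)-6-[(2R)-2-{[(3R)-3-{[(3R)-3,4-bis(benzyloxy)butanoyl]oxy}butanoyl]oxy}propyl]benzoic acid | C[C@H](CC(=O)O[C@H](C)Cc1cc(OCc2ccccc2)cc(OCc2ccccc2)c1C(=O)O)OC(=O)C[C@@H](OCc1ccccc1)COCc1ccccc1 | intermediate
14 | (R)-3-hydroxybutanoic acid | C[C@@H](O)CC(=O)O | starting material
15 | benzyl (3R)-3-hydroxybutanoate | C[C@@H](O)CC(=O)OCc1ccccc1 | intermediate
16 | (2S)-4-(benzyloxy)-4-oxobutan-2-yl 2,4-bis(benzyloxy)-6-[(2R)-2-{[(3R)-3-{[(3R)-3,4-bis(benzyloxy)butanoyl]oxy}butanoyl]oxy}propyl]benzoate | C[C@H](CC(=O)O[C@H](C)Cc1cc(OCc2ccccc2)cc(OCc2ccccc2)c1C(=O)O[C@@H](C)CC(=O)OCc1ccccc1)OC(=O)C[C@@H](OCc1ccccc1)COCc1ccccc1 | intermediate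
17 | (3S)-3-({2-[(2R)-2-{[(3R)-3-{[(3R)-3,4-dihydroxybutanoyl]oxy}butanoyl]oxy}propyl]-4,6-dihydroxybenzoyl}oxy)butanoic acid | C[C@H](CC(=O)O[C@H](C)Cc1cc(O)cc(O)c1C(=O)O[C@@H](C)CC(=O)O)OC(=O)C[C@@H](O)CO | target

**Count and risks**

Total step count: 11.
Longest linear sequence: 8 steps (from 6 through steps 3, 4, 5, 6, 7, 8, 10 and 11). From bromide 1 the count is 7.

Steps most likely to fail:

Step 2 (the step proposed as a new method). Three processes threaten it: a second epoxide/CO insertion at the newly formed hydroxyl, leading to oligoester growth; slow alcoholysis of the acyl–Co(CO)4 intermediate by a secondary alcohol that is present only in a few-fold amount; and isomerisation of the epoxide by HCo(CO)4. Should any of these dominate, the same two bonds would be made from alcohol 4 by known chemistry at the ketone oxidation level. Thermal acetoacetylation of 4 with 2,2,6-trimethyl-4H-1,3-dioxin-4-one (xylene, 130 °C) should give (2R)-1-[3,5-bis(benzyloxy)phenyl]propan-2-yl 3-oxobutanoate F1. Noyori asymmetric hydrogenation of its ketone with RuCl2[(R)-BINAP] (H2 50 bar, MeOH–CH2Cl2, 50 °C) should then set the (3R) carbinol under catalyst control and return to 5. RuCl2[(R)-BINAP] should not cleave the aryl benzyl ethers.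

Step 10. The oxyphosphonium of the β-hydroxy ester may eliminate to the crotonate faster than the hindered carboxylate displaces it, so that the alcohol partner is consumed without ester formation. In that case the ester would be made with retention from the enantiomeric alcohol. Acid 13 would be converted under neutral conditions with 1-chloro-N,N,2-trimethylprop-1-en-1-amine (CH2Cl2, 0 °C) into 2,4-bis(benzyloxy)-6-[(2R)-2-{[(3R)-3-{[(3R)-3,4-bis(benzyloxy)butanoyl]oxy}butanoyl]oxy}propyl]benzoyl chloride F2. This would acylate benzyl (3S)-3-hydroxybutanoate F3, made from commercial (S)-3-hydroxybutanoic acid with BnBr and KHCO3 as in step 9, in the presence of Et3N and DMAP, and so arrive at 16 directly.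

Step 7. The chloroiminium ion may attack the ring carbon flanked by the two benzyloxy groups, or the bulky substrate may not convert at temperatures that the esters and ethers tolerate. The carboxyl carbon would then be introduced by halogenation and carbonylation starting from 10. N-Iodosuccinimide in MeCN should iodinate the ring carbon ortho to the side chain and para to a benzyloxy group, giving (2R)-4-{[(2R)-1-[3,5-bis(benzyloxy)-2-iodophenyl]propan-2-yl]oxy}-4-oxobutan-2-yl (3R)-3,4-bis(benzyloxy)butanoate F4. Hydroxycarbonylation with Pd(OAc)2 and Xantphos (CO 1 atm, KOAc, DMF–H2O, 70 °C) should convert F4 straight into acid 13, so that steps 7 and 8 are both bypassed.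

Further compounds
F1 | step 2 | (2R)-1-[3,5-bis(benzyloxy)phenyl]propan-2-yl 3-oxobutanoate | CC(=O)CC(=O)O[C@H](C)Cc1cc(OCc2ccccc2)cc(OCc2ccccc2)c1
F2 | step 10 | 2,4-bis(benzyloxy)-6-[(2R)-2-{[(3R)-3-{[(3R)-3,4-bis(benzyloxy)butanoyl]oxy}butanoyl]oxy}propyl]benzoyl chloride | C[C@H](CC(=O)O[C@H](C)Cc1cc(OCc2ccccc2)cc(OCc2ccccc2)c1C(=O)Cl)OC(=O)C[C@@H](OCc1ccccc1)COCc1ccccc1
F3 | step 10 | benzyl (3S)-3-hydroxybutanoate | C[C@H](O)CC(=O)OCc1ccccc1
F4 | step 7 | (2R)-4-{[(2R)-1-[3,5-bis(benzyloxy)-2-iodophenyl]propan-2-yl]oxy}-4-oxobutan-2-yl (3R)-3,4-bis(benzyloxy)butanoate | C[C@H](CC(=O)O[C@H](C)Cc1cc(OCc2ccccc2)cc(OCc2ccccc2)c1I)OC(=O)C[C@@H](OCc1ccccc1)COCc1ccccc1
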